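**Retrosynthetic overview**

1. The plan rests on ring B (C1, C5–C10; daucane numbering, C15 on C1, C14 on C8, β = face of C15). C6 is its only oxygenated carbon and lies between C5 and C7, so C5–C6–C7 is read as an oxyallyl cation and C1=C10–C9=C8 as a diene. The C2–C3–C4 chain of ring A (C1–C5) already ties that diene to C5.
2. Late disconnections: the C6–O ester goes back to dauc-8-ene-4β,6α-diol and veratric acid. The 6α-OH comes from the 6-ketone by hydride delivered from the 4β-OH. The C8=C9 bond comes from a 7,9-dien-6-one by 1,6-reduction, and that dienone from the Δ9-6-ketone by C7–C8 dehydrogenation.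
3. Key disconnection: C1–C5 and C7–C8 are cut together (retro-(4+3)). Rings A and B form in the same step from an open chain; no ring exists before it.
4. The chloromethyl ketone comes from the C6 aldehyde plus a CH2Cl unit (C7). The (E,E)-diene comes from the C1≡C10 alkyne by syn-methylalumination (C15) and coupling with a propenyl unit (C9, C8, C14).
5. Both chain ends arise by ozonolysis of (S)-terpinen-4-ol, whose carbinol carbon is C4 with its isopropyl group and whose ring carbons become C1–C6 in line.

Key step: step 9

Remark: (S)-(+)-terpinen-4-ol is assumed to be used in enantiomerically pure form (enriched first if the purchased lot is not). C4 is the only stereocentre brought in; all others are set relative to it.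

**Route**

Step 1
Reactants: 1 (S)-terpinen-4-ol
Product: 2 (S)-terpinen-4-ol triethylsilyl ether
Conditions: TESOTf, 2,6-lutidine, CH2Cl2, 0 → 23 °C
Reagents that add atoms: triethylsilyl trifluoromethanesulfonate CC[Si](CC)(CC)OS(=O)(=O)C(F)(F)F
Why: O-silylation of a tertiary alcohol with a silyl triflate and a hindered pyridine base is reliable, leaves C4 untouched, and the ether later blocks retro-aldol cleavage of the β-oxygenated carbonyl intermediates.

Step 2
Reactants: 2 (S)-terpinen-4-ol triethylsilyl ether
Product: 4 (3S)-6-oxo-3-(propan-2-yl)-3-(triethylsilyloxy)heptanal, via secondary ozonide 3 (not isolated)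
Conditions: O3, CH2Cl2, −78 °C; then PPh3, −78 → 23 °C
Reagents that add atoms: ozone [O-][O+]=O
Why: Ozonolysis with reductive work-up cleaves the only C=C bond and gives the two chain ends at different oxidation levels (aldehyde carbon = C6, methyl ketone carbon = C1); the ozonide centres vanish on reduction and C4 is not involved.

Step 3
Reactants: 4 (3S)-6-oxo-3-(propan-2-yl)-3-(triethylsilyloxy)heptanal
Product: 5 (5S)-7,7-dimethoxy-5-(propan-2-yl)-5-(triethylsilyloxy)heptan-2-one
Conditions: HC(OMe)3, CeCl3·7H2O (0.3 equiv), MeOH, 0 → 23 °C; NaHCO3 quench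
Reagents that add atoms: trimethyl orthoformate COC(OC)OC; methanol CO
Why: Cerium-chloride-mediated chemoselective acetalisation converts aldehydes much faster than ketones, so C6 is masked while the methyl ketone stays free for the strong-base step.

Step 4
Reactants: 5 (5S)-7,7-dimethoxy-5-(propan-2-yl)-5-(triethylsilyloxy)heptan-2-one
Product: 7 (5S)-7,7-dimethoxy-5-(propan-2-yl)-5-(triethylsilyloxy)hept-1-yne, via enol diethyl phosphate 6 (not isolated)
Conditions: LiN(iPr)2 (1.1 equiv), THF, −78 °C; ClP(O)(OEt)2, −78 → 23 °C; then LiN(iPr)2 (2.3 equiv), −78 → 23 °C; aq. NH4Cl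
Reagents that add atoms: none
Why: Methyl ketone to terminal alkyne conversion through the kinetic (methyl-side) enolate, O-phosphorylation and E2 loss of diethyl phosphate with excess amide base; the former methyl carbon becomes C10 and no stereocentre is affected.

Step 5
Reactants: 7 (5S)-7,7-dimethoxy-5-(propan-2-yl)-5-(triethylsilyloxy)hept-1-yne; 8 (E)-1-bromoprop-1-ene
Product: 10 (2E,4E,8S)-10,10-dimethoxy-5-methyl-8-(propan-2-yl)-8-(triethylsilyloxy)deca-2,4-diene, via alkenyldimethylalane 9 (not isolated)
Conditions: Me3Al (2.5 equiv), Cp2ZrCl2 (0.25 equiv), H2O (1 equiv), CH2Cl2, −23 °C; then THF, ZnCl2 (0.5 equiv), Pd(PPh3)4 (5 mol %), 8 (3 equiv), 0 → 23 °C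
Reagents that add atoms: trimethylaluminium C[Al](C)C; (E)-1-bromoprop-1-ene C/C=C/Br
Why: Zirconium-catalysed Negishi carboalumination adds methyl (C15) to C1 and aluminium to C10 in a syn fashion, which fixes the (E) geometry of C1=C10, and the Pd/Zn-catalysed Negishi cross-coupling proceeds with retention at both alkenyl carbons to give the (E,E)-diene; the short cold carbometalation and the THF of the coupling stage keep the aluminium Lewis acid from opening the acetal.

Step 6
Reactants: 10 (2E,4E,8S)-10,10-dimethoxy-5-methyl-8-(propan-2-yl)-8-(triethylsilyloxy)deca-2,4-diene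
Product: 11 (3S,6E,8E)-6-methyl-3-(propan-2-yl)-3-(triethylsilyloxy)deca-6,8-dienal
Conditions: PPTS (0.2 equiv), acetone/H2O 9:1, 23 → 35 °C
Reagents that add atoms: water O
Why: Mild acid-catalysed acetal hydrolysis frees the aldehyde while the hindered tertiary silyl ether and the diene remain intact and no base is present to eliminate the β-silyloxy group.

Step 7
Reactants: 11 (3S,6E,8E)-6-methyl-3-(propan-2-yl)-3-(triethylsilyloxy)deca-6,8-dienal; 12 chloroiodomethane
Product: 13 (4S,7E,9E)-1-chloro-7-methyl-4-(propan-2-yl)-4-(triethylsilyloxy)undeca-7,9-dien-2-ol (both C2 epimers)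
Conditions: 12 (1.5 equiv), MeLi·LiBr (1.4 equiv), THF/Et2O, −78 °C; aq. NH4Cl at −78 °C
Reagents that add atoms: chloroiodomethane ClCI
Why: Chloromethyllithium made by iodine–lithium exchange in the presence of the aldehyde (Barbier-type carbenoid 1,2-addition) is trapped faster than it decomposes and the cold quench prevents epoxide closure; the new carbinol centre (C6) forms without control and is removed in step 8.

Step 8
Reactants: 13 (4S,7E,9E)-1-chloro-7-methyl-4-(propan-2-yl)-4-(triethylsilyloxy)undeca-7,9-dien-2-ol
Product: 14 (4S,7E,9E)-1-chloro-7-methyl-4-(propan-2-yl)-4-(triethylsilyloxy)undeca-7,9-dien-2-one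
Conditions: Dess–Martin periodinane, NaHCO3, CH2Cl2, 0 → 23 °C
Reagents that add atoms: none
Why: Dess–Martin oxidation of a secondary alcohol under buffered, non-basic conditions gives the α-chloro ketone without touching the diene, the chloride or the silyl ether.

Step 9
Reactants: 14 (4S,7E,9E)-1-chloro-7-methyl-4-(propan-2-yl)-4-(triethylsilyloxy)undeca-7,9-dien-2-one
Product: 16 4β-triethylsilyloxy-5α-H-dauc-9-en-6-one (trans-fused; C15 β; isopropyl α; C14 α), via oxyallyl cation 15 (not isolated)
Conditions: NaOCH2CF3 (1.5 equiv), CF3CH2OH, 0.01 M, 0 → 23 °C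
Reagents that add atoms: none
Why: Trifluoroethoxide enolises 14 reversibly toward C5 and the enolate loses chloride from C7 in the ionising, weakly nucleophilic alcohol to give the 2-oxidoallyl cation 15, a two-electron three-carbon unit (C5–C6–C7) that adds across the four-electron diene C1=C10–C9=C8; the closest known reaction type is the intramolecular (4+3) cycloaddition of oxyallyl cations generated from α-halo ketones with tethered 1,3-dienes, which gives hydroazulenones. Ring B (seven-membered) closes as the (4+3) ring through the new C7–C8 and C1–C5 bonds, and ring A (five-membered) closes in the same event as the tether ring through C1–C5, a 5-exo attack of C5 on the diene terminus C1. Because C1 is fully substituted the addition is expected to be asynchronous, with C7–C8 bonding running ahead and positive charge building at the tertiary allylic C1 before C5 closes on it. C1 is controlled by the C4 stereocentre through the folding of the C2–C3–C4 chain: the oxyallyl carbon C6 lies anti to the isopropyl group on the neighbouring C4 and beside the slimmer silyloxy group, so isopropyl and C10 become cis and pseudo-equatorial on the new cyclopentane; C5 is controlled relative to C1 by the extended arrangement open to the (E)-C1=C10 bond with the chain in the outside position, which leads to the trans fusion (C5 stays epimerisable through the C6 enolate); C8 follows from the (E)-C8=C9 bond under suprafacial addition and is removed in step 10. The step needs facial selectivity at C1 relative to C4, secured by the size difference between isopropyl and silyloxy on C4, and periselectivity for the seven-membered ring over Favorskii contraction and (3+2) closure, which the non-nucleophilic medium and the three-carbon tether are chosen to favour.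

Step 10
Reactants: 16 4β-triethylsilyloxy-5α-H-dauc-9-en-6-one
Product: 18 4β-triethylsilyloxy-5α-H-dauca-7,9-dien-6-one, via lithium enolate 17 (not isolated)
Conditions: LiN(iPr)2 (1.2 equiv), THF, −78 °C; then N-tert-butylbenzenesulfinimidoyl chloride (1.3 equiv), −78 °C
Reagents that add atoms: none
Why: Mukaiyama dehydrogenation: the kinetic enolate forms at C7 because the C5 methine lies between two fully substituted carbons, its sulfilimine adduct undergoes syn-elimination toward C8 (the only β-carbon bearing hydrogen), and any C8 epimers of 16 converge because C8 becomes trigonal.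

Step 11
Reactants: 18 4β-triethylsilyloxy-5α-H-dauca-7,9-dien-6-one
Product: 20 4β-triethylsilyloxy-5α-H-dauc-8-en-6-one, via lithium dienolate 19 (not isolated)
Conditions: Li (4 equiv), NH3(l)/THF, t-BuOH (1 equiv), −78 °C, 10 min; solid NH4Cl, −78 °C
Reagents that add atoms: none
Why: Dissolving-metal 1,6-reduction of a linearly conjugated dienone: two electrons and a proton at the δ-carbon C10 give the extended dienolate 19, and its kinetic C-protonation at the α-carbon C7 leaves the C8=C9 bond out of conjugation; C5 is never enolised.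

Step 12
Reactants: 20 4β-triethylsilyloxy-5α-H-dauc-8-en-6-one
Product: 21 4β-hydroxy-5α-H-dauc-8-en-6-one
Conditions: HF·pyridine, pyridine, THF, 0 → 23 °C
Reagents that add atoms: none
Why: Fluoride-induced Si–O cleavage under buffered, weakly acidic conditions avoids retro-aldol opening of the β-hydroxy ketone and migration of the β,γ-double bond.

Step 13
Reactants: 21 4β-hydroxy-5α-H-dauc-8-en-6-one
Product: 22 dauc-8-ene-4β,6α-diol (jaeschkeanadiol)
Conditions: Me4NBH(OAc)3 (5 equiv), MeCN/AcOH 1:1, −20 °C
Reagents that add atoms: none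
Why: Evans–Saksena hydroxyl-directed reduction: the 4β-hydroxyl displaces acetate on boron and hydride is delivered intramolecularly through a six-membered transition state to the β face of C6, which sets the 6α-hydroxyl (anti-1,3-diol).

Step 14
Reactants: 22 dauc-8-ene-4β,6α-diol; 23 veratric acid
Product: 24 4β-hydroxydauc-8-en-6α-yl 3,4-dimethoxybenzoate (target)
Conditions: 23 (1.5 equiv), DCC (1.6 equiv), DMAP (0.3 equiv), CH2Cl2, 23 °C
Reagents that add atoms: veratric acid COc1ccc(C(=O)O)cc1OC
Why: Steglich esterification acylates the secondary 6-hydroxyl selectively because the tertiary 4-hydroxyl is far less reactive; no stereocentre changes.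

**Compound list**

1 | (S)-terpinen-4-ol [(1S)-4-methyl-1-(propan-2-yl)cyclohex-3-en-1-ol] | CC1=CC[C@](O)(C(C)C)CC1 | starting material
2 | (S)-terpinen-4-ol triethylsilyl ether | CC1=CC[C@](O[Si](CC)(CC)CC)(C(C)C)CC1 | intermediate
3 | secondary ozonide of 2 (1,2,4-trioxolane across the former C=C; epimers at the ozonide carbons) | CC12CC[C@@](O[Si](CC)(CC)CC)(C(C)C)CC(OO1)O2 | intermediate
4 | (3S)-6-oxo-3-(propan-2-yl)-3-(triethylsilyloxy)heptanal | O=CC[C@](O[Si](CC)(CC)CC)(C(C)C)CCC(C)=O | intermediate
5 | (5S)-7,7-dimethoxy-5-(propan-2-yl)-5-(triethylsilyloxy)heptan-2-one | COC(OC)C[C@](O[Si](CC)(CC)CC)(C(C)C)CCC(C)=O | intermediate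
6 | diethyl (5S)-7,7-dimethoxy-5-(propan-2-yl)-5-(triethylsilyloxy)hept-1-en-2-yl phosphate | COC(OC)C[C@](O[Si](CC)(CC)CC)(C(C)C)CCC(=C)OP(=O)(OCC)OCC | intermediate
7 | (5S)-7,7-dimethoxy-5-(propan-2-yl)-5-(triethylsilyloxy)hept-1-yne | COC(OC)C[C@](O[Si](CC)(CC)CC)(C(C)C)CCC#C | intermediate
8 | (E)-1-bromoprop-1-ene | C/C=C/Br | starting material
9 | [(1E,5S)-7,7-dimethoxy-2-methyl-5-(propan-2-yl)-5-(triethylsilyloxy)hept-1-enyl]dimethylalane | COC(OC)C[C@](O[Si](CC)(CC)CC)(C(C)C)CC/C(C)=C/[Al](C)C | intermediate
10 | (2E,4E,8S)-10,10-dimethoxy-5-methyl-8-(propan-2-yl)-8-(triethylsilyloxy)deca-2,4-diene | COC(OC)C[C@](O[Si](CC)(CC)CC)(C(C)C)CC/C(C)=C/C=C/C | intermediate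
11 | (3S,6E,8E)-6-methyl-3-(propan-2-yl)-3-(triethylsilyloxy)deca-6,8-dienal | O=CC[C@](O[Si](CC)(CC)CC)(C(C)C)CC/C(C)=C/C=C/C | intermediate
12 | chloroiodomethane | ClCI | starting material
13 | (4S,7E,9E)-1-chloro-7-methyl-4-(propan-2-yl)-4-(triethylsilyloxy)undeca-7,9-dien-2-ol (C2 epimers) | ClCC(O)C[C@](O[Si](CC)(CC)CC)(C(C)C)CC/C(C)=C/C=C/C | intermediate
14 | (4S,7E,9E)-1-chloro-7-methyl-4-(propan-2-yl)-4-(triethylsilyloxy)undeca-7,9-dien-2-one | ClCC(=O)C[C@](O[Si](CC)(CC)CC)(C(C)C)CC/C(C)=C/C=C/C | intermediate
15 | 2-oxidoallyl cation from 14 (C5–C6–C7) | [CH2+]C([O-])=C[C@](O[Si](CC)(CC)CC)(C(C)C)CC/C(C)=C/C=C/C | intermediate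
16 | 4β-triethylsilyloxy-5α-H-dauc-9-en-6-one (trans-fused; C15 β; isopropyl α; C14 α) | O=C2C[C@@H](C)C=C[C@@]3(C)CC[C@@](O[Si](CC)(CC)CC)(C(C)C)[C@H]23 | intermediate
17 | lithium C6–C7 enolate of 16 | [Li]OC2=C[C@@H](C)C=C[C@@]3(C)CC[C@@](O[Si](CC)(CC)CC)(C(C)C)[C@H]23 | intermediate
18 | 4β-triethylsilyloxy-5α-H-dauca-7,9-dien-6-one | O=C2C=C(C)C=C[C@@]3(C)CC[C@@](O[Si](CC)(CC)CC)(C(C)C)[C@H]23 | intermediate
19 | lithium 4β-triethylsilyloxy-5α-H-dauca-6,8-dien-6-olate | [Li]OC2=CC(C)=CC[C@@]3(C)CC[C@@](O[Si](CC)(CC)CC)(C(C)C)[C@H]23 | intermediate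
20 | 4β-triethylsilyloxy-5α-H-dauc-8-en-6-one | O=C2CC(C)=CC[C@@]3(C)CC[C@@](O[Si](CC)(CC)CC)(C(C)C)[C@H]23 | intermediate
21 | 4β-hydroxy-5α-H-dauc-8-en-6-one | O=C2CC(C)=CC[C@@]3(C)CC[C@@](O)(C(C)C)[C@H]23 | intermediate
22 | dauc-8-ene-4β,6α-diol (jaeschkeanadiol; 5α-H, trans-fused) | O[C@H]2CC(C)=CC[C@@]3(C)CC[C@@](O)(C(C)C)[C@H]23 | intermediate
23 | veratric acid (3,4-dimethoxybenzoic acid) | COc1ccc(C(=O)O)cc1OC | starting material
24 | 4β-hydroxydauc-8-en-6α-yl 3,4-dimethoxybenzoate | COc1ccc(C(=O)O[C@H]2CC(C)=CC[C@@]3(C)CC[C@@](O)(C(C)C)[C@H]23)cc1OC | target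

**Step count**

Total: 14 steps. Longest linear sequence: 14 steps (1 → 24); 8, 12 and 23 enter as purchased.

**Steps most likely to fail**

Step 9. The oxyallyl cation carries no substituent at C7 and is short-lived. It may collapse to a cyclopropanone and undergo Favorskii contraction, or be captured by the solvent. After stepwise bonding at the hindered diene terminus it may close in a (3+2) sense. The C5 enolate may expel silyloxide, and facial or ring-fusion selectivity may be low. The fallback keeps the same bond formation but stabilises the cation with a chlorine on C7. It sets out from 11: addition of LiCHCl2 (from CH2Cl2 and LiN(iPr)2, THF, −100 °C) should give (4S,7E,9E)-1,1-dichloro-7-methyl-4-(propan-2-yl)-4-(triethylsilyloxy)undeca-7,9-dien-2-ol F1. Dess–Martin oxidation should give the dichloromethyl ketone F2. With NaOCH2CF3 in CF3CH2OH this ionises to the chlorine-stabilised 1-chloro-2-oxidoallyl cation F3, a type of cation that resists ring contraction and lives longer, and cycloaddition should give 7-chloro-4β-triethylsilyloxy-5α-H-dauc-9-en-6-one F4. Zn dust in AcOH at 23 °C removes the α-chlorine and the route is rejoined at 16.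

Step 11. The dienolate may be protonated at C9 instead of C7, the C8=C9 bond may drift back into conjugation under the basic quench, or reduction may run on to the saturated ketone. The fallback sets out from 18 and avoids any enolate: 1,4-hydrogenation of the cisoid ring diene C7=C8–C9=C10 with (naphthalene)Cr(CO)3 (10 mol %) and H2 (5 MPa) in acetone at 45 °C adds hydrogen to C7 and C10 only and leaves C8=C9. The enone itself is transoid and cannot react this way. The route is rejoined at 20; this fallback makes no new compound (F0).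

Step 13. Acetate exchange at the hindered tertiary 4-hydroxyl may be slow, so that undirected hydride attack from the open α face competes and facial selectivity erodes. The fallback sets out from 21 and uses that α-face preference: Narasaka–Prasad reduction (Et2BOMe, NaBH4, THF/MeOH, −78 °C), with external hydride attacking the boron chelate, should give dauc-8-ene-4β,6β-diol F5. Mitsunobu esterification with 23 (PPh3, DIAD, toluene, 0 → 23 °C) then inverts C6, the tertiary hydroxyl being inert. The route is rejoined at 24.

**Further compounds**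

F1 | step 9 | (4S,7E,9E)-1,1-dichloro-7-methyl-4-(propan-2-yl)-4-(triethylsilyloxy)undeca-7,9-dien-2-ol (C2 epimers) | ClC(Cl)C(O)C[C@](O[Si](CC)(CC)CC)(C(C)C)CC/C(C)=C/C=C/C
F2 | step 9 | (4S,7E,9E)-1,1-dichloro-7-methyl-4-(propan-2-yl)-4-(triethylsilyloxy)undeca-7,9-dien-2-one | ClC(Cl)C(=O)C[C@](O[Si](CC)(CC)CC)(C(C)C)CC/C(C)=C/C=C/C
F3 | step 9 | 1-chloro-2-oxidoallyl cation from F2 | Cl[CH+]C([O-])=C[C@](O[Si](CC)(CC)CC)(C(C)C)CC/C(C)=C/C=C/C
F4 | step 9 | 7-chloro-4β-triethylsilyloxy-5α-H-dauc-9-en-6-one (C7 epimers) | O=C2C(Cl)[C@@H](C)C=C[C@@]3(C)CC[C@@](O[Si](CC)(CC)CC)(C(C)C)[C@H]23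
F0 | step 11 | none | none
F5 | step 13 | dauc-8-ene-4β,6β-diol | O[C@@H]2CC(C)=CC[C@@]3(C)CC[C@@](O)(C(C)C)[C@H]23
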